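**Retrosynthetic overview**

1. Numbering: ring A = C1(OAc)–C2(OAc)–C3(Me,OH)–C4(Me; side chain C11=C12–butenolide)–C5(H)–C10(Me); ring B = C5–C6–C7–C8=C9(Me)–C10; β = face of the C10 methyl. Late disconnections: C12–C13 (Heck; the butenolide is bought as a ring) and the ring-A oxygens (C1 ketone reduction, OH-directed cis-dihydroxylation of C2=C3), leading back to a bicyclic enone.
2. Key disconnection: the C8=C9 double bond of ring B, made by a (2+2)/retro-(2+2) olefin metathesis–carbonyl olefination that joins a C9 methyl ketone on C10 to a terminal olefin at the end of the C5 side chain.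
3. Enabling feature: ring B is a 1-methylcyclohexene whose olefinic carbon C9 sits directly on the quaternary fusion carbon C10, next to oxygenated C1. C9 and its methyl can therefore enter as an aldol unit on a C1 enolate and C6–C8 as a cuprate at C5; the two chains are trans on ring A and fix the trans fusion before the ring is closed.
4. The monocyclic keto-olefin comes from a cross-conjugated cyclohexadienone by one-pot conjugate addition/aldol (sets C5 and C10). The dienone comes from an auxiliary-controlled Birch reduction–methylation of a 2,5-dimethylbenzamide (sets quaternary C4; all ring-A methyls and C11 are then in place).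
5. Order of rings: ring A is the arene ring of the starting material (never closed), ring B is the only ring closure of the route (step 6), and the butenolide ring is attached intact in the last step.

Key step: step 6

Assumption: the (R)-auxiliary is taken to give the (R)-configured C4 centre in step 2, by analogy with the behaviour of 2-alkylbenzamides of this auxiliary; should the sense be opposite, the commercial (S)-auxiliary is used and nothing else changes.

**Route**

Step 1
Reactants: 1 2,5-dimethylbenzoyl chloride; 2 (R)-2-(methoxymethyl)pyrrolidine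
Product: 3 N-(2,5-dimethylbenzoyl)-(R)-2-(methoxymethyl)pyrrolidine
Conditions: Et3N, DMAP (cat.), CH2Cl2, 0 °C → rt
Reagents that add atoms: none
Why: Acylation of the secondary amine by the acid chloride (Schotten–Baumann-type amide formation); the only stereocentre is that of the proline-derived auxiliary and it is not touched.

Step 2
Reactants: 3 N-(2,5-dimethylbenzoyl)-(R)-2-(methoxymethyl)pyrrolidine
Product: 5 (R)-1,2,5-trimethylcyclohexa-2,5-diene-1-carboxamide of the auxiliary (diene amide), via potassium amide enolate 4 (not isolated)
Conditions: K (2.2 equiv), NH3(l)/THF, t-BuOH (1 equiv), −78 °C; then MeI, −78 °C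
Reagents that add atoms: iodomethane (CI)
Why: Auxiliary-controlled Birch reduction–alkylation: K/NH3 reduces the benzamide at the ipso and para carbons to the amide enolate 4 of fixed geometry, and MeI then attacks the ipso carbon (C4) from the face left open by the methoxymethyl arm, which sets the quaternary C4 centre and leaves the two methyl-bearing olefins (C2=C3, C5=C10) unconjugated.

Step 3
Reactants: 5 diene amide
Product: 6 (R)-1,2,5-trimethyl-4-oxocyclohexa-2,5-diene-1-carboxamide of the auxiliary (cross-conjugated dienone with C1 ketone)
Conditions: Rh2(cap)4 (1 mol %), t-BuOOH (70 % aq., 5 equiv), K2CO3 (0.5 equiv), CH2Cl2, rt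
Reagents that add atoms: tert-butyl hydroperoxide (CC(C)(C)OO)
Why: Dirhodium caprolactamate/TBHP allylic oxidation at the doubly allylic C1 methylene, the weakest C–H bond and the only unhindered position of the pentadienyl radical (C3 and C5 adjoin quaternary C4), should give the cross-conjugated dienone; the quaternary C4 blocks aromatisation.

Step 4
Reactants: 6 cross-conjugated dienone; 7 but-3-enylmagnesium bromide; 8 acetaldehyde
Product: 10 aldol (C1 ketone and C2=C3 enone with 4β-methyl/4α-carboxamide and 5β-but-3-enyl and 10β-methyl/10α-(1-hydroxyethyl) groups; both C9 epimers), via bromomagnesium enolate 9 (not isolated)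
Conditions: 7 (1.5 equiv), CuBr·SMe2 (10 mol %), THF, −78 → −40 °C; then 8 (3 equiv), −78 °C; AcOH/THF quench at −78 °C
Reagents that add atoms: none
Why: Copper-catalysed 1,4-addition of the Grignard reagent (Kharasch type) occurs only at C5, the β-carbon of the less substituted enone arm (C3 is fully substituted), on the face opposite the bulky carboxamide of C4 (sets C5 with C6 cis to the C4 methyl); the magnesium enolate 9 then undergoes aldol addition to acetaldehyde at C10 anti to the new C5 chain (sets the quaternary C10 centre; the C9 carbinol centre is erased in step 5).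

Step 5
Reactants: 10 aldol
Product: 11 keto-olefin (as 10 but with a 10α-acetyl group; non-enolisable 1,3-diketone)
Conditions: Dess–Martin periodinane, NaHCO3, CH2Cl2, 0 °C → rt
Reagents that add atoms: none
Why: Dess–Martin oxidation of the secondary carbinol under buffered, non-basic conditions, which avoids retro-aldol cleavage of the congested β-hydroxy ketone; no stereocentre is affected.

Step 6
Reactants: 11 keto-olefin; 12 molybdenum(VI) 2,6-diisopropylphenylimido neophylidene bis(hexafluoro-tert-butoxide) complex
Product: 14 trans-fused bicyclic enone amide (ring B closed; C1 ketone and C2=C3 and C8=C9 with 5α-H and 10β-methyl and 4β-methyl/4α-carboxamide), via molybdenum alkylidene 13 (not isolated)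
Conditions: 12 (1.1 equiv), C6H6, 20 → 50 °C, Ar
Reagents that add atoms: none
Why: The neophylidene complex first undergoes (2+2) cycloaddition/cycloreversion with the unhindered terminal olefin of 11 (olefin metathesis), which releases 3-methyl-3-phenylbut-1-ene and places the Mo alkylidene on C8 (13). This alkylidene then adds across the C9 methyl ketone in an intramolecular Wittig-like (2+2) to an oxamolybdacyclobutane that cycloreverts to the C8=C9 olefin and a Mo(VI) oxo species, which makes the closure irreversible; the closest known reaction type is the stoichiometric Mo-alkylidene olefin metathesis/carbonyl olefination of olefinic methyl ketones to 1-methylcycloalkenes (five- to seven-membered). Ring B closes as a six-membered ring by attack of the C8 alkylidene carbon on the exocyclic C9 carbonyl (6-exo with respect to C=O), so the trisubstituted olefin and its methyl group arise in place with no positional isomers. No new stereocentre is formed: the trans fusion is carried by the trans-diequatorial C5 chain and C10 acetyl group set in step 4, and the tether allows only the ring (cis) olefin. The step needs selectivity for the terminal olefin over the enone olefin and for the C9 ketone over the C1 enone carbonyl and the C11 amide carbonyl; the trisubstituted electron-poor olefin is inert to the alkylidene, olefination at C1 would give a bridgehead (anti-Bredt) olefin, and tertiary amides react far more slowly with Mo alkylidenes than ketones.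

Step 7
Reactants: 14 bicyclic enone amide
Product: 15 diol (1β-hydroxy and C11 hydroxymethyl; C2=C3 and C8=C9 retained)
Conditions: LiH2N·BH3 (from BH3·NH3 and LDA, 6 equiv), THF, 0 → 23 °C; aq. NH4Cl
Reagents that add atoms: none
Why: Lithium amidotrihydroborate reduces the hindered tertiary amide to the primary alcohol with C–N cleavage (releasing the auxiliary) and reduces the enone carbonyl 1,2; hydride adds to C1 from the α-face, anti to the axial C10 methyl, which sets the equatorial (β) C1 hydroxyl.

Step 8
Reactants: 15 diol
Product: 17 tetraol (1β,2α,3α-triol with C11 hydroxymethyl), via osmate(VI) ester 16 (not isolated)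
Conditions: OsO4 (1.05 equiv), TMEDA (1.1 equiv), CH2Cl2, −78 → −40 °C; then ethylenediamine, rt
Reagents that add atoms: osmium tetroxide (O=[Os](=O)(=O)=O)
Why: Hydrogen-bond-directed dihydroxylation: the OsO4·TMEDA complex is delivered by the C11 hydroxyl to the α-face of the C2=C3 olefin, the face that is also free of the two axial methyl groups (C4, C10) and anti to the C1 hydroxyl, and suprafacial (3+2) addition sets C2 and C3; the C8=C9 olefin has no hydroxyl within reach of its open face and should react more slowly at low temperature.

Step 9
Reactants: 17 tetraol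
Product: 18 aldehyde triol (C11 aldehyde; 1β,2α,3α-triol)
Conditions: TEMPO (0.1 equiv), PhI(OAc)2 (1.2 equiv), CH2Cl2, rt
Reagents that add atoms: none
Why: TEMPO/PhI(OAc)2 oxidation (oxoammonium mechanism) is selective for the primary alcohol over the hindered secondary and tertiary alcohols and stops at the non-enolisable neopentyl aldehyde.

Step 10
Reactants: 18 aldehyde triol
Product: 19 aldehyde diacetate (1β,2α-diacetoxy; 3α-hydroxy; C11 aldehyde)
Conditions: Ac2O, pyridine, DMAP (cat.), CH2Cl2, 0 °C → rt
Reagents that add atoms: acetic anhydride (CC(=O)OC(C)=O)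
Why: DMAP-catalysed acetylation esterifies the two secondary hydroxyls while the tertiary C3 hydroxyl is too hindered to react; the weakly basic medium should not trigger retro-aldol opening of the β-hydroxy aldehyde.

Step 11
Reactants: 19 aldehyde diacetate
Product: 20 vinyl diacetate (4α-vinyl; C11=C12H2)
Conditions: CH2I2, Zn, Ti(OiPr)4, THF, rt
Reagents that add atoms: diiodomethane (ICI)
Why: Takai–Lombardo methylenation with the gem-dizinc/titanium reagent is non-basic and aldehyde-selective, so the acetates survive and the β-hydroxy aldehyde cannot undergo the retro-aldol cleavage that a phosphorus ylide could cause.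

Step 12
Reactants: 20 vinyl diacetate; 21 4-bromofuran-2(5H)-one
Product: 22 target CNP0383656.1
Conditions: Pd(OAc)2 (10 mol %), n-Bu4NCl, NaHCO3, DMF, 60 °C
Reagents that add atoms: none
Why: Mizoroki–Heck coupling: oxidative addition of Pd(0) to the β-bromobutenolide, insertion at the terminal carbon of the neopentyl-type vinyl group and syn β-hydride elimination, which can only give the (E)-C11=C12 olefin because C4 is quaternary; the trisubstituted ring olefin does not insert.

**Compound list**

1 | 2,5-dimethylbenzoyl chloride | Cc1ccc(C)c(c1)C(Cl)=O | starting material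
2 | (R)-2-(methoxymethyl)pyrrolidine | COC[C@H]1CCCN1 | starting material
3 | N-(2,5-dimethylbenzoyl)-(R)-2-(methoxymethyl)pyrrolidine | Cc1ccc(C)c(c1)C(=O)N1CCC[C@@H]1COC | intermediate
4 | potassium amide enolate of the 1,4-dihydrobenzamide (O cis to the methyl-bearing C3) | [K+].[O-]/C(N1CCC[C@@H]1COC)=C1\C(C)=CCC(C)=C1 | intermediate
5 | (R)-1,2,5-trimethylcyclohexa-2,5-diene-1-carboxamide of the (R)-auxiliary | C1C=C(C)[C@](C)(C(=O)N2CCC[C@@H]2COC)C=C1C | intermediate
6 | (R)-1,2,5-trimethyl-4-oxocyclohexa-2,5-diene-1-carboxamide of the (R)-auxiliary | O=C1C=C(C)[C@](C)(C(=O)N2CCC[C@@H]2COC)C=C1C | intermediate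
7 | but-3-enylmagnesium bromide | C=CCC[Mg]Br | starting material
8 | acetaldehyde | CC=O | starting material
9 | bromomagnesium enolate (C1–O–Mg, C1=C10; 5β-but-3-enyl) | Br[Mg]OC1=C(C)[C@H](CCC=C)[C@@](C)(C(=O)N2CCC[C@@H]2COC)C(C)=C1 | intermediate
10 | aldol: C1 ketone, C2=C3, 4β-Me/4α-carboxamide, 5β-but-3-enyl, 10β-Me/10α-(1-hydroxyethyl), C9 epimers | O=C1C=C(C)[C@](C)(C(=O)N2CCC[C@@H]2COC)[C@@H](CCC=C)[C@]1(C)C(C)O | intermediate
11 | keto-olefin: as 10 with 10α-acetyl | O=C1C=C(C)[C@](C)(C(=O)N2CCC[C@@H]2COC)[C@@H](CCC=C)[C@]1(C)C(C)=O | intermediate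
12 | molybdenum(VI) 2,6-diisopropylphenylimido neophylidene bis(hexafluoro-tert-butoxide) | CC(C)c1cccc(C(C)C)c1N=[Mo](=CC(C)(C)c1ccccc1)(OC(C)(C(F)(F)F)C(F)(F)F)OC(C)(C(F)(F)F)C(F)(F)F | starting material
13 | molybdenum alkylidene at C8 of the keto-olefin | O=C1C=C(C)[C@](C)(C(=O)N2CCC[C@@H]2COC)[C@@H](CCC=[Mo](=Nc2c(C(C)C)cccc2C(C)C)(OC(C)(C(F)(F)F)C(F)(F)F)OC(C)(C(F)(F)F)C(F)(F)F)[C@]1(C)C(C)=O | intermediate
14 | trans-fused bicyclic enone amide: C1 ketone, C2=C3, C8=C9, 5α-H, 10β-Me, 4β-Me/4α-carboxamide | O=C1C=C(C)[C@](C)(C(=O)N3CCC[C@@H]3COC)[C@H]2CCC=C(C)[C@]12C | intermediate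
15 | diol: 1β-OH, 4α-hydroxymethyl | O[C@H]1C=C(C)[C@](C)(CO)[C@H]2CCC=C(C)[C@]12C | intermediate
16 | cyclic osmate(VI) ester of the 2α,3α-diol (TMEDA chelate on Os, ligand not drawn) | O[C@H]1[C@@H]3O[Os](=O)(=O)O[C@]3(C)[C@](C)(CO)[C@H]2CCC=C(C)[C@]12C | intermediate
17 | tetraol: 1β,2α,3α-triol, 4α-hydroxymethyl | O[C@H]1[C@H](O)[C@](C)(O)[C@](C)(CO)[C@H]2CCC=C(C)[C@]12C | intermediate
18 | aldehyde triol: 1β,2α,3α-triol, 4α-formyl | O[C@H]1[C@H](O)[C@](C)(O)[C@](C)(C=O)[C@H]2CCC=C(C)[C@]12C | intermediate
19 | aldehyde diacetate: 1β,2α-diacetoxy, 3α-OH, 4α-formyl | CC(=O)O[C@H]1[C@H](OC(C)=O)[C@](C)(O)[C@](C)(C=O)[C@H]2CCC=C(C)[C@]12C | intermediate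
20 | vinyl diacetate: 1β,2α-diacetoxy, 3α-OH, 4α-vinyl | CC(=O)O[C@H]1[C@H](OC(C)=O)[C@](C)(O)[C@](C)(C=C)[C@H]2CCC=C(C)[C@]12C | intermediate
21 | 4-bromofuran-2(5H)-one | O=C1C=C(Br)CO1 | starting material
22 | CNP0383656.1 | CC(=O)O[C@H]1[C@H](OC(C)=O)[C@](C)(O)[C@](C)(/C=C/C2=CC(=O)OC2)[C@H]2CCC=C(C)[C@]12C | target

**Totals and risks**

Total step count: 12. Longest linear sequence: 12 steps (from 1).

The three steps most likely to fail:

Step 6. The Lewis-acidic molybdenum centre may be tied up by chelation to the 1,3-dicarbonyl unit, or the carbonyl olefination at the neopentyl ketone may be slower than decomposition of the alkylidene, so that the ring does not close. The fallback sets out from 11 and comes back at 14. The two events are separated: chemoselective Tebbe methylenation of the non-conjugated C9 methyl ketone (Tebbe reagent, THF, −40 → 0 °C; the cross-conjugated C1 carbonyl is the less electrophilic ketone) should give isopropenyl triene F1. Ring-closing olefin metathesis between the isopropenyl group and the terminal olefin with a second-generation ruthenium benzylidene catalyst (toluene, 80 °C) should then give 14 with loss of ethylene.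

Step 8. Site selectivity between the two trisubstituted olefins may be lost, or the allylic C1 hydroxyl may deliver the reagent to the β-face. The fallback sets out from 14 and comes back at 17, and uses only enone-specific chemistry. Weitz–Scheffer epoxidation of the enone from the α-face (t-BuOOH, Triton B, THF) should give epoxy ketone F2. SmI2 (THF/MeOH, −78 °C) should open it at C2 to β-hydroxy ketone F3 with the 3α-hydroxyl in place. The dianion (LDA, 2.2 equiv, THF, −78 °C) is then hydroxylated at C2 from the α-face with 2-(phenylsulfonyl)-3-phenyloxaziridine to give dihydroxy ketone F4. Lithium amidotrihydroborate should finally reduce the C1 ketone (hydride from the α-face) and the amide together to 17.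

Step 12. Insertion at the hindered vinyl group may be slow, with base-induced decomposition of the bromobutenolide competing. The fallback sets out from 19 and comes back at 22. Takai iodo-olefination of the aldehyde (CrCl2, CHI3, THF, 0 °C) should give (E)-vinyl iodide F5. Stille coupling of F5 with 4-(tributylstannyl)furan-2(5H)-one F6 (made from 21 with hexabutylditin and Pd(PPh3)4 in toluene) under Pd2(dba)3/AsPh3/CuI in NMP at rt should then give 22 with the (E)-olefin retained.

Further compounds
F1 | step 6 | isopropenyl triene: as 11 with 10α-isopropenyl in place of acetyl | O=C1C=C(C)[C@](C)(C(=O)N2CCC[C@@H]2COC)[C@@H](CCC=C)[C@]1(C)C(C)=C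
F2 | step 8 | 2α,3α-epoxy ketone of 14 | O=C1[C@@H]3O[C@]3(C)[C@](C)(C(=O)N4CCC[C@@H]4COC)[C@H]2CCC=C(C)[C@]12C
F3 | step 8 | 3α-hydroxy ketone (C2 methylene) | O=C1C[C@](C)(O)[C@](C)(C(=O)N3CCC[C@@H]3COC)[C@H]2CCC=C(C)[C@]12C
F4 | step 8 | 2α,3α-dihydroxy ketone | O=C1[C@H](O)[C@](C)(O)[C@](C)(C(=O)N3CCC[C@@H]3COC)[C@H]2CCC=C(C)[C@]12C
F5 | step 12 | (E)-vinyl iodide diacetate | CC(=O)O[C@H]1[C@H](OC(C)=O)[C@](C)(O)[C@](C)(/C=C/I)[C@H]2CCC=C(C)[C@]12C
F6 | step 12 | 4-(tributylstannyl)furan-2(5H)-one | O=C1C=C([Sn](CCCC)(CCCC)CCCC)CO1
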